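All runs are calculated for an exercise, noise included.

**Late slowing.** Late in the beta run, a stirred flask in which substrate and partner make target, the target gains 0.00580 h⁻¹ of the charge, less than the 0.0350 h⁻¹ of its first hours. You have to rank flasks that differ in how the two go in.

| flask | substrate | partner | remark | time |
|---|---|---|---|---|
| beta | 0.037 M | 0.0666 M | run made earlier |  |
| zeta | 0.037 M | 0.10 M | run made earlier |  |
| Monday's | 0.037 M (fed, over 15 h) | 0.0666 M | all else is in the flask from the start; the feed brings no volume worth counting | 40 h |
| Wednesday's | 0.037 M | 0.0666 M (fed, over 15 h) | all else is in the flask from the start; the feed brings no volume worth counting | 40 h |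
| Sunday's | 0.037 M | 0.0666 M | everything together at the start | 40 h |
| Saturday's | 0.037 M (fed, over 4.0 h) | 0.0666 M | all else is in the flask from the start; the feed brings no volume worth counting | 40 h |
| Thursday's | 0.037 M | 0.0666 M (in portions, 4, over 15 h) | first portion at the start, last at 15 h | 40 h |

- beta (time / h: target / %): 3.00: 10.5; 6.00: 18.2; 10.0: 24.3; 15.0: 30.1; 20.0: 33.9; 25.0: 36.8
- zeta (time / h: target / %): 0.667: 4.6; 1.00: 6.7; 1.33: 7.7; 2.50: 12.8; 3.00: 15.2; 5.00: 23.0; 8.00: 31.2

(each reading ± 0.5 percentage points)

1. the flask with the highest amount of target, in percent of the substrate charged ("all alike" if they lie within 1.5 percentage points) (Monday's / Wednesday's / Sunday's / Saturday's / Thursday's / all alike)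
2. final target, as a percentage of the substrate charged, in Monday's
3. final target, as a percentage of the substrate charged, in Wednesday's
4. final target, as a percentage of the substrate charged, in Sunday's
5. final target, as a percentage of the substrate charged, in Saturday's
6. final target, as a percentage of the substrate charged, in Thursday's

- the numbers in the tables scatter by 0.5 percentage points (one standard deviation)

**Fade time.** Place those two rates at their mid-times, and the rate falls by a factor of e in 11.7 h, the fade time. Start rate times fade time, cut off at 40 h, gives 39.6%, my figure for Sunday's, where nothing waits.

**Delay number.** A steady feed over 15 h and portions spread evenly over it both make the fed charge wait 7.50 h on average. So Monday's, Wednesday's and Thursday's share 0.642, the delay number, mean wait over fade time (a Damköhler number). Saturday's has 0.171.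

**Reading it.** With [partner] and [substrate] unseen, I split the fade evenly between them: a fed species meets the other's fade, so target shrinks by exp(-D/2). That gives 28.7% for the three and 36.3% for Saturday's, with Sunday's first. The number cannot see which species is fed. If one species held the whole fade, feeding the other gives 20.8% and feeding it costs nothing, so one number holds if the fade is shared.

**The forecast.** It puts Monday's first, with 45.5%, then Saturday's 43.5%, Sunday's 42.5%, Thursday's 29.5% and Wednesday's 27%: “Feeding substrate keeps s low and suppresses the self-reaction”. We part on Monday's, which I place at 28.7%.

**The result.** Sunday's holds most, 40.5%; Saturday's gives 38.5%, and Monday's, Wednesday's and Thursday's give 33.0%, 33.0% and 33.3%.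

    substrate + partner → target (k = 0.0110 M⁻¹ min⁻¹)
    substrate → side product A (k = 2.20 × 10⁻⁵ min⁻¹)
    2 substrate → side product B (k = 0.00810 M⁻¹ min⁻¹)
    partner → decomposition product (k = 7.20 × 10⁻⁶ min⁻¹)
    partner → decomposed reagent (k = 6.10 × 10⁻⁴ min⁻¹)

**Neighbour flask.** Monday's and Sunday's put the cost at 0.320 per unit of delay number; on Saturday's 0.171 that gives 38.4%, against 38.5%. Now take Monday's with 0.022 M of substrate. If the substrate's even share of the fade shrinks with its charge, the fade time becomes 14.7 h and the delay number 0.512, so the reckoning gives 40.7%. The neighbour gives 37.2%, more than Monday's 33.0%, and 21.8% of its substrate has gone to side product B after 40.0 h.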